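**Retrosynthetic overview**
1. Target 15 ⇐ tri-O-methyl ether 14 (global O-demethylation) ⇐ tertiary carbamate 13 (reductive carbamate cleavage).
2. Key disconnection: the bond between the carbinol carbon and the 4-methylpentyl chain. The (R)-α-lithiated benzylic carbamate 12 (an α-oxy carbanion, i.e. a carbinol carbon used as the nucleophile) is alkylated with 1-bromo-4-methylpentane 11 with inversion, which sets the quaternary stereocenter directly.
3. Diarylmethane bond: aryllithium from the ring C bromide 7 adds to the ring B aldehyde 4, followed by ionic deoxygenation.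
4. Diaryl ether bond: copper-catalysed O-arylation of orsellinaldehyde 1 (ring B) with the ring A bromide 2. The secondary carbinol that feeds the key step comes from CBS reduction of acetophenone 5.
5. No ring is formed: rings A, B and C are all bought as benzene derivatives and joined in the order A–B (ether), B–C (methylene), then side chain.

Assumption: the stereocenter in the given SMILES is read as (R); compounds 1, 2, 5 and 11 are taken as catalogue chemicals.

**Step 1**
Reactants: 1 2,4-dihydroxy-6-methylbenzaldehyde (orsellinaldehyde); 2 1-bromo-3-methoxy-5-methylbenzene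
Product: 4 2-methoxy-4-(3-methoxy-5-methylphenoxy)-6-methylbenzaldehyde, via phenol aldehyde 3 (not isolated)
Conditions: CuI (10 mol%), picolinic acid (20 mol%), K3PO4 (3.5 equiv), DMSO, 90 °C; then MeI (3 equiv), 35 °C
Reagents that add atoms: iodomethane, CI
Why: Ullmann-type copper-catalysed O-arylation occurs at the more acidic, unhindered 4-OH (the 2-OH is hydrogen-bonded to the formyl group and flanked by it), and the remaining phenoxide is then capped in the same pot by Williamson methylation.

**Step 2**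
Reactants: 5 1-(4-bromo-2-methoxyphenyl)ethan-1-one
Product: 6 (1R)-1-(4-bromo-2-methoxyphenyl)ethan-1-ol
Conditions: (S)-Me-CBS oxazaborolidine, (3aS)-1-methyl-3,3-diphenyltetrahydro-1H,3H-pyrrolo[1,2-c][1,3,2]oxazaborole (10 mol%), BH3·SMe2 (0.7 equiv), THF, 0 °C; MeOH, then aqueous work-up
Reagents that add atoms: none
Why: Corey–Bakshi–Shibata reduction, in which the (S)-oxazaborolidine binds the ketone with the aryl group as the large substituent and delivers hydride to the Si face, giving the (R)-carbinol as for acetophenone.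

**Step 3**
Reactants: 6 (1R)-1-(4-bromo-2-methoxyphenyl)ethan-1-ol
Product: 7 (1R)-1-(4-bromo-2-methoxyphenyl)ethyl N,N-diisopropylcarbamate
Conditions: NaH (1.3 equiv), THF, 0 °C; iPr2NCOCl (1.2 equiv), reflux
Reagents that add atoms: N,N-diisopropylcarbamoyl chloride, CC(C)N(C(C)C)C(Cl)=O
Why: O-carbamoylation of the sodium alkoxide does not touch the C–O bond of the stereocenter, so (R) is retained, and it installs the hindered, lithium-chelating carbamate needed for the key step.

**Step 4**
Reactants: 7 (1R)-1-(4-bromo-2-methoxyphenyl)ethyl N,N-diisopropylcarbamate; 4 2-methoxy-4-(3-methoxy-5-methylphenoxy)-6-methylbenzaldehyde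
Product: 10 (1R)-1-[2-methoxy-4-[[2-methoxy-4-(3-methoxy-5-methylphenoxy)-6-methylphenyl]methyl]phenyl]ethyl N,N-diisopropylcarbamate, via aryllithium 8 (not isolated), via diarylmethanol 9 (not isolated)
Conditions: nBuLi (1.05 equiv), THF, −78 °C, 10 min; then 4, −78 °C; then CH2Cl2, Et3SiH (3 equiv), CF3CO2H (10 equiv), −40 → 0 °C
Reagents that add atoms: none
Why: Bromine–lithium exchange at −78 °C outruns deprotonation next to the carbamate, the aryllithium adds 1,2 to the aldehyde, and the doubly benzylic carbinol (ortho-methoxy and para-aryloxy on ring B) ionises in CF3CO2H far faster than the secondary carbamate and is trapped by Et3SiH (ionic hydrogenation).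

**Step 5**
Reactants: 10 (1R)-1-[2-methoxy-4-[[2-methoxy-4-(3-methoxy-5-methylphenoxy)-6-methylphenyl]methyl]phenyl]ethyl N,N-diisopropylcarbamate; 11 1-bromo-4-methylpentane
Product: 13 (2R)-2-[2-methoxy-4-[[2-methoxy-4-(3-methoxy-5-methylphenoxy)-6-methylphenyl]methyl]phenyl]-6-methylheptan-2-yl N,N-diisopropylcarbamate, via benzyllithium 12 (not isolated)
Conditions: sBuLi (1.3 equiv), TMEDA (1.3 equiv), Et2O, −78 °C, 1 h; then 11 (3 equiv), −78 °C, 8 h; MeOH quench at −78 °C
Reagents that add atoms: none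
Why: Hoppe-type carbamate-directed deprotonation gives, with retention, a configurationally stable chelated tertiary α-oxybenzyllithium in which the carbinol carbon (an electrophile in ordinary carbonyl chemistry) is the nucleophile, and its SE2 alkylation by the primary bromide anti to lithium (inversion) converts (R)-10 into the (R)-configured quaternary center.

**Step 6**
Reactants: 13 (2R)-2-[2-methoxy-4-[[2-methoxy-4-(3-methoxy-5-methylphenoxy)-6-methylphenyl]methyl]phenyl]-6-methylheptan-2-yl N,N-diisopropylcarbamate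
Product: 14 (2R)-2-[2-methoxy-4-[[2-methoxy-4-(3-methoxy-5-methylphenoxy)-6-methylphenyl]methyl]phenyl]-6-methylheptan-2-ol
Conditions: LiAlH4 (5 equiv), THF, reflux; Fieser work-up
Reagents that add atoms: none
Why: Reductive carbamate cleavage, in which hydride attacks the carbamate carbonyl and releases the tertiary alkoxide without breaking the C–O bond at the stereocenter, so the configuration is untouched.

**Step 7**
Reactants: 14 (2R)-2-[2-methoxy-4-[[2-methoxy-4-(3-methoxy-5-methylphenoxy)-6-methylphenyl]methyl]phenyl]-6-methylheptan-2-ol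
Product: 15 (2R)-2-[2-hydroxy-4-[[2-hydroxy-4-(3-hydroxy-5-methylphenoxy)-6-methylphenyl]methyl]phenyl]-6-methylheptan-2-ol
Conditions: nBuLi (10 equiv), Ph2PH (9 equiv), THF, 0 °C; then 14, 65 °C; H2O, dilute HCl to pH 7 at 0 °C
Reagents that add atoms: none
Why: Nucleophilic aryl methyl ether cleavage (SN2 at methyl by LiPPh2) removes all three O-methyl groups under basic, Lewis-acid-free conditions in which the tertiary benzylic carbinol sits as an inert lithium alkoxide, so neither ionisation nor ortho-quinone methide formation can erode the stereocenter.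

**Compound list**
1 | 2,4-dihydroxy-6-methylbenzaldehyde (orsellinaldehyde) | O=Cc1c(C)cc(O)cc1O | starting material
2 | 1-bromo-3-methoxy-5-methylbenzene | COc1cc(C)cc(Br)c1 | starting material
3 | 2-hydroxy-4-(3-methoxy-5-methylphenoxy)-6-methylbenzaldehyde (present as its potassium phenoxide) | O=Cc1c(C)cc(Oc2cc(C)cc(OC)c2)cc1O | intermediate
4 | 2-methoxy-4-(3-methoxy-5-methylphenoxy)-6-methylbenzaldehyde | O=Cc1c(C)cc(Oc2cc(C)cc(OC)c2)cc1OC | intermediate
5 | 1-(4-bromo-2-methoxyphenyl)ethan-1-one | CC(=O)c1ccc(Br)cc1OC | starting material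
6 | (1R)-1-(4-bromo-2-methoxyphenyl)ethan-1-ol | C[C@@H](O)c1ccc(Br)cc1OC | intermediate
7 | (1R)-1-(4-bromo-2-methoxyphenyl)ethyl N,N-diisopropylcarbamate | C[C@@H](OC(=O)N(C(C)C)C(C)C)c1ccc(Br)cc1OC | intermediate
8 | {4-[(1R)-1-(N,N-diisopropylcarbamoyloxy)ethyl]-3-methoxyphenyl}lithium | C[C@@H](OC(=O)N(C(C)C)C(C)C)c1ccc([Li])cc1OC | intermediate
9 | (1R)-1-[4-[hydroxy[2-methoxy-4-(3-methoxy-5-methylphenoxy)-6-methylphenyl]methyl]-2-methoxyphenyl]ethyl N,N-diisopropylcarbamate (both carbinol epimers; lithium alkoxide until acid is added) | C[C@@H](OC(=O)N(C(C)C)C(C)C)c1ccc(C(O)c2c(C)cc(Oc3cc(C)cc(OC)c3)cc2OC)cc1OC | intermediate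
10 | (1R)-1-[2-methoxy-4-[[2-methoxy-4-(3-methoxy-5-methylphenoxy)-6-methylphenyl]methyl]phenyl]ethyl N,N-diisopropylcarbamate | C[C@@H](OC(=O)N(C(C)C)C(C)C)c1ccc(Cc2c(C)cc(Oc3cc(C)cc(OC)c3)cc2OC)cc1OC | intermediate
11 | 1-bromo-4-methylpentane | CC(C)CCCBr | starting material
12 | [(1R)-1-(N,N-diisopropylcarbamoyloxy)-1-[2-methoxy-4-[[2-methoxy-4-(3-methoxy-5-methylphenoxy)-6-methylphenyl]methyl]phenyl]ethyl]lithium (TMEDA-chelated) | C[C@@]([Li])(OC(=O)N(C(C)C)C(C)C)c1ccc(Cc2c(C)cc(Oc3cc(C)cc(OC)c3)cc2OC)cc1OC | intermediate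
13 | (2R)-2-[2-methoxy-4-[[2-methoxy-4-(3-methoxy-5-methylphenoxy)-6-methylphenyl]methyl]phenyl]-6-methylheptan-2-yl N,N-diisopropylcarbamate | C[C@](CCCC(C)C)(OC(=O)N(C(C)C)C(C)C)c1ccc(Cc2c(C)cc(Oc3cc(C)cc(OC)c3)cc2OC)cc1OC | intermediate
14 | (2R)-2-[2-methoxy-4-[[2-methoxy-4-(3-methoxy-5-methylphenoxy)-6-methylphenyl]methyl]phenyl]-6-methylheptan-2-ol | C[C@](CCCC(C)C)(O)c1ccc(Cc2c(C)cc(Oc3cc(C)cc(OC)c3)cc2OC)cc1OC | intermediate
15 | (2R)-2-[2-hydroxy-4-[[2-hydroxy-4-(3-hydroxy-5-methylphenoxy)-6-methylphenyl]methyl]phenyl]-6-methylheptan-2-ol | Cc1cc(O)cc(Oc2cc(C)c(Cc3ccc([C@](C)(O)CCCC(C)C)c(O)c3)c(O)c2)c1 | target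

**Totals and risks**
Total step count: 7. Longest linear sequence: 6 steps (5 → 6 → 7 → 10 → 13 → 14 → 15); the other branch (1 → 4) joins at step 4.

The three steps most likely to fail:

Step 5 (key alkylation). The tertiary benzyllithium may react sluggishly with an unactivated primary bromide, lose configurational integrity, or compete with deprotonation at the diarylmethane CH2. The fallback sets out from 10 and comes back at 14. Compound 10 is lithiated to 12 exactly as before, but is then borylated with tris(4-methylpentyl)borane F1 (made beforehand from BH3·SMe2 and 4-methylpent-1-ene). The borane adds anti to lithium to give the lithium borate complex F2. On warming, one 4-methylpentyl group shifts from boron to carbon with loss of the carbamate, giving the tertiary borane F3. Oxidation with NaOH/H2O2 (retention) gives 14 directly, so 13 and step 6 are skipped. Inversion at borylation, inversion in the 1,2-shift and retention in the oxidation again convert (R)-10 into (R)-14.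

Step 1 (Ullmann coupling). An electron-poor, chelating dihydroxybenzaldehyde is a weak nucleophile toward an electron-rich aryl bromide, and some 2-O-arylation is possible. The fallback sets out from 1 and comes back at 4, with the roles of the two rings reversed. Tf2O/pyridine at −20 °C sulfonylates the free 4-OH selectively to give 4-formyl-3-hydroxy-5-methylphenyl trifluoromethanesulfonate F4. MeI/K2CO3 in acetone then gives 4-formyl-3-methoxy-5-methylphenyl trifluoromethanesulfonate F5. Palladium-catalysed C–O coupling of this electron-poor aryl sulfonate with commercial 3-methoxy-5-methylphenol gives 4 (Pd(OAc)2, tBuXPhos = 2-di-tert-butylphosphino-2′,4′,6′-triisopropylbiphenyl, K3PO4, toluene, 100 °C).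

Step 4 (addition and ionic hydrogenation). CF3CO2H could ionise the enantioenriched secondary benzylic carbamate and erode its configuration. The fallback sets out from 4 and 7 and comes back at 10 without any acid. NaBH4 in MeOH reduces 4 to [2-methoxy-4-(3-methoxy-5-methylphenoxy)-6-methylphenyl]methanol F6. SOCl2 in CH2Cl2 at 0 °C converts this to 2-(chloromethyl)-1-methoxy-5-(3-methoxy-5-methylphenoxy)-3-methylbenzene F7, used crude. Compound 7 is converted through 8 with ZnCl2 into chloro{4-[(1R)-1-(N,N-diisopropylcarbamoyloxy)ethyl]-3-methoxyphenyl}zinc F8. Negishi coupling of F7 with F8 (Pd(PPh3)4, THF, 25–50 °C) gives 10.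

**Further compounds**
F1 | step 5 | tris(4-methylpentyl)borane | CC(C)CCCB(CCCC(C)C)CCCC(C)C
F2 | step 5 | lithium [(1S)-1-(N,N-diisopropylcarbamoyloxy)-1-[2-methoxy-4-[[2-methoxy-4-(3-methoxy-5-methylphenoxy)-6-methylphenyl]methyl]phenyl]ethyl]tris(4-methylpentyl)borate | C[C@]([B-](CCCC(C)C)(CCCC(C)C)CCCC(C)C)(OC(=O)N(C(C)C)C(C)C)c1ccc(Cc2c(C)cc(Oc3cc(C)cc(OC)c3)cc2OC)cc1OC.[Li+]
F3 | step 5 | [(2S)-2-[2-methoxy-4-[[2-methoxy-4-(3-methoxy-5-methylphenoxy)-6-methylphenyl]methyl]phenyl]-6-methylheptan-2-yl]bis(4-methylpentyl)borane | C[C@@](B(CCCC(C)C)CCCC(C)C)(CCCC(C)C)c1ccc(Cc2c(C)cc(Oc3cc(C)cc(OC)c3)cc2OC)cc1OC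
F4 | step 1 | 4-formyl-3-hydroxy-5-methylphenyl trifluoromethanesulfonate | O=Cc1c(C)cc(OS(=O)(=O)C(F)(F)F)cc1O
F5 | step 1 | 4-formyl-3-methoxy-5-methylphenyl trifluoromethanesulfonate | O=Cc1c(C)cc(OS(=O)(=O)C(F)(F)F)cc1OC
F6 | step 4 | [2-methoxy-4-(3-methoxy-5-methylphenoxy)-6-methylphenyl]methanol | OCc1c(C)cc(Oc2cc(C)cc(OC)c2)cc1OC
F7 | step 4 | 2-(chloromethyl)-1-methoxy-5-(3-methoxy-5-methylphenoxy)-3-methylbenzene | ClCc1c(C)cc(Oc2cc(C)cc(OC)c2)cc1OC
F8 | step 4 | chloro{4-[(1R)-1-(N,N-diisopropylcarbamoyloxy)ethyl]-3-methoxyphenyl}zinc | C[C@@H](OC(=O)N(C(C)C)C(C)C)c1ccc([Zn]Cl)cc1OC
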